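Retrosynthesis: the fifteen benzyl ethers come off last. Each flavan unit is then opened, bottom unit first, at C4–C4a (ring C), at the bond from C4 to the next ring A, and at O1–C2. This returns three copies of one C2–C3–C4 chain block, one 3,5-dioxygenated phenol (top ring A) and two portions of one 4-magnesiated 3,5-dioxyphenyl silyl ether (middle and bottom rings A).
Enabling feature: each interflavan bond ends at C6 of the lower ring A, para to C8a–O1 and flanked by C5–O and C7–O. Ring A of the lower unit plus C4 of the upper unit is therefore a symmetric 2,6-dioxygenated 4-oxybenzyl unit, whose para oxygen makes C4 a para-quinone methide and whose two carbons ortho to that oxygen (future C4a and C8) are equivalent.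
Forward order: the chain grows from the top. Each cycle joins O1 to C2 (Mitsunobu), joins C4 to the next ring A (aryl Grignard reagent), and closes ring C by C4–C4a bond formation onto the quinone methide, which frees the phenol for the next cycle. Rings C arise top, middle, bottom, the last by reductive Friedel–Crafts closure.
Stereochemistry: C3 of every unit comes from an auxiliary-controlled anti glycolate aldol. C2 comes from Mitsunobu inversion of the benzylic carbinol (anti block to 2,3-cis, 2R,3R). C4 of the top and middle units is set in the ring closure (3,4-trans, 4β).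

Key step: step 13

Assumption: the anti glycolate aldol is taken to run through an open transition state on the thione-chelated titanium enolate, so that the (R)-configured auxiliary delivers the (2S,3S) adduct; should the facial sense prove opposite, the enantiomeric auxiliary would be used and nothing else changes.

Step 1
Reactants: 1 (R)-4-benzyl-1,3-oxazolidine-2-thione; 2 (benzyloxy)acetyl chloride
Product: 3 (R)-4-benzyl-3-[(benzyloxy)acetyl]-1,3-oxazolidine-2-thione
Conditions: Et3N, CH2Cl2, 0 °C to rt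
Reagents that add atoms: none
Why: N-acylation of the auxiliary by the acid chloride, the N-acyl compound being the thermodynamically preferred isomer.

Step 2
Reactants: 3 (R)-4-benzyl-3-[(benzyloxy)acetyl]-1,3-oxazolidine-2-thione; 4 3,4-bis(benzyloxy)benzaldehyde
Product: 6 (R)-4-benzyl-3-[(2S,3S)-2-(benzyloxy)-3-[3,4-bis(benzyloxy)phenyl]-3-hydroxypropanoyl]-1,3-oxazolidine-2-thione, via chlorotitanium enolate 5 (not isolated)
Conditions: TiCl4, i-Pr2NEt, CH2Cl2, −78 °C; then 4 premixed with further TiCl4, −78 °C; aq. NH4Cl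
Reagents that add atoms: none
Why: anti-selective titanium glycolate aldol of an N-glycolyl oxazolidinethione, in which the Z-enolate adds through an open transition state to the TiCl4-bound aldehyde (2,3-anti) on the face turned away from the benzyl group of the auxiliary, which should set C2 and C3 both as S.

Step 3
Reactants: 6 (R)-4-benzyl-3-[(2S,3S)-2-(benzyloxy)-3-[3,4-bis(benzyloxy)phenyl]-3-hydroxypropanoyl]-1,3-oxazolidine-2-thione
Product: 7 (2S,3S)-2-(benzyloxy)-3-[3,4-bis(benzyloxy)phenyl]-3-hydroxy-N-methoxy-N-methylpropanamide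
Conditions: MeNH(OMe)·HCl, imidazole, CH2Cl2, rt
Reagents that add atoms: N,O-dimethylhydroxylamine hydrochloride, Cl.CNOC
Why: aminolysis of the activated thioimide to the Weinreb amide, which tolerates the free hydroxyl and returns the auxiliary.

Step 4
Reactants: 8 2-bromoresorcinol
Product: 9 2-bromo-1,3-bis(tert-butyldimethylsilyloxy)benzene
Conditions: TBSCl, imidazole, DMF, rt
Reagents that add atoms: tert-butyldimethylsilyl chloride, CC(C)(C)[Si](C)(C)Cl
Why: O-silylation; silyl ethers are used for the borylation because, unlike benzyl ethers, they offer the iridium catalyst no unhindered aromatic C-H bond.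

Step 5
Reactants: 9 2-bromo-1,3-bis(tert-butyldimethylsilyloxy)benzene
Product: 10 2-[4-bromo-3,5-bis(tert-butyldimethylsilyloxy)phenyl]-4,4,5,5-tetramethyl-1,3,2-dioxaborolane
Conditions: [Ir(OMe)(cod)]2 (cat.), 4,4'-di-tert-butyl-2,2'-bipyridine (cat.), B2pin2, THF, 80 °C
Reagents that add atoms: bis(pinacolato)diboron, CC1(C)OB(B2OC(C)(C)C(C)(C)O2)OC1(C)C
Why: sterically governed iridium-catalysed aromatic C-H borylation, which should take the only C-H bond without an ortho substituent (C5, para to bromine) and leave the C-Br bond alone.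

Step 6
Reactants: 10 2-[4-bromo-3,5-bis(tert-butyldimethylsilyloxy)phenyl]-4,4,5,5-tetramethyl-1,3,2-dioxaborolane
Product: 11 2-[3,5-bis(benzyloxy)-4-bromophenyl]-4,4,5,5-tetramethyl-1,3,2-dioxaborolane
Conditions: CsF, BnBr, DMF, rt
Reagents that add atoms: benzyl bromide, BrCc1ccccc1
Why: fluoride cleavage of the aryl silyl ethers with Williamson benzylation of the phenoxides in the same pot, under which an aryl pinacol boronate is stable.

Step 7
Reactants: 11 2-[3,5-bis(benzyloxy)-4-bromophenyl]-4,4,5,5-tetramethyl-1,3,2-dioxaborolane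
Product: 12 3,5-bis(benzyloxy)-4-bromophenol
Conditions: 30% aq. H2O2, aq. NaOH, THF, 0 °C
Reagents that add atoms: hydrogen peroxide, OO
Why: oxidation of the arylboronate to the phenol by 1,2-migration of the aryl group from boron to oxygen.

Step 8
Reactants: 12 3,5-bis(benzyloxy)-4-bromophenol
Product: 13 [3,5-bis(benzyloxy)-4-bromophenoxy]triisopropylsilane
Conditions: TIPSCl, imidazole, DMF, rt
Reagents that add atoms: triisopropylsilyl chloride, CC(C)[Si](Cl)(C(C)C)C(C)C
Why: O-silylation of the unhindered phenol gives a fluoride-labile mask of the para oxygen that withstands Grignard reagent formation and use.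

Step 9
Reactants: 7 (2S,3S)-2-(benzyloxy)-3-[3,4-bis(benzyloxy)phenyl]-3-hydroxy-N-methoxy-N-methylpropanamide; 14 3,5-bis(benzyloxy)phenol
Product: 15 (2S,3R)-2-(benzyloxy)-3-[3,4-bis(benzyloxy)phenyl]-3-[3,5-bis(benzyloxy)phenoxy]-N-methoxy-N-methylpropanamide
Conditions: PPh3, DIAD, toluene, −20 to 0 °C
Reagents that add atoms: none
Why: Mitsunobu etherification of the secondary benzylic alcohol by the phenol with SN2 inversion, which turns the anti block into the 2,3-cis pattern (future C2 becomes R), the adjacent alkoxy amide and the low temperature disfavouring ionisation and elimination.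

Step 10
Reactants: 15 (2S,3R)-2-(benzyloxy)-3-[3,4-bis(benzyloxy)phenyl]-3-[3,5-bis(benzyloxy)phenoxy]-N-methoxy-N-methylpropanamide
Product: 16 (2S,3R)-2-(benzyloxy)-3-[3,4-bis(benzyloxy)phenyl]-3-[3,5-bis(benzyloxy)phenoxy]propanal
Conditions: i-Bu2AlH, THF, −78 °C; aq. potassium sodium tartrate
Reagents that add atoms: none
Why: Weinreb amide reduction, which stops at the aldehyde because the chelated aluminate collapses only on work-up; the aldehyde is used at once to protect the centre alpha to the carbonyl.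

Step 11
Reactants: 13 [3,5-bis(benzyloxy)-4-bromophenoxy]triisopropylsilane
Product: 17 [2,6-bis(benzyloxy)-4-(triisopropylsilyloxy)phenyl]magnesium bromide (titrated THF solution, stored under argon)
Conditions: Mg turnings, LiCl, i-Bu2AlH (1 mol%, activation), THF, rt
Reagents that add atoms: magnesium, [Mg]
Why: LiCl-promoted insertion of magnesium into the aryl C-Br bond (Grignard reagent formation), to which the benzyl and silyl ethers are inert; the solution keeps under argon, so one batch should serve both additions (steps 12 and 16).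

Step 12
Reactants: 17 [2,6-bis(benzyloxy)-4-(triisopropylsilyloxy)phenyl]magnesium bromide; 16 (2S,3R)-2-(benzyloxy)-3-[3,4-bis(benzyloxy)phenyl]-3-[3,5-bis(benzyloxy)phenoxy]propanal
Product: 18 1-[2,6-bis(benzyloxy)-4-(triisopropylsilyloxy)phenyl]-2-(benzyloxy)-3-[3,4-bis(benzyloxy)phenyl]-3-[3,5-bis(benzyloxy)phenoxy]propan-1-ol (both C1 epimers; C2 and C3 as in 16)
Conditions: 17 (THF solution), THF, −78 to −20 °C; H2O
Reagents that add atoms: none
Why: Grignard 1,2-addition of the arylmagnesium reagent to the aldehyde, the low basicity of the magnesium reagent disfavouring enolisation and beta-elimination of the aryloxy group; the new carbinol centre is left uncontrolled because the next step erases it.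

Step 13
Reactants: 18 1-[2,6-bis(benzyloxy)-4-(triisopropylsilyloxy)phenyl]-2-(benzyloxy)-3-[3,4-bis(benzyloxy)phenyl]-3-[3,5-bis(benzyloxy)phenoxy]propan-1-ol
Product: 21 (2R,3R)-3,5,7-tris(benzyloxy)-2-[3,4-bis(benzyloxy)phenyl]-4β-[2,6-bis(benzyloxy)-4-hydroxyphenyl]chroman (3,4-trans; penta-O-benzyl-epicatechin arylated at C4), via phenol carbinol 19 (not isolated), via para-quinone methide 20 (not isolated)
Conditions: n-Bu4NF, THF, 0 °C; then CF3CO2H, CH2Cl2, −40 to 0 °C
Reagents that add atoms: none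
Why: Proposed new method: fluoride frees the para phenol and acid ionises the doubly ortho-oxygenated 4-hydroxybenzyl alcohol 19 to the para-quinone methide 20 (the deprotonated trioxybenzyl cation), whose exocyclic carbon, the future C4, is attacked by a carbon ortho to the ether oxygen of the 3,5-bis(benzyloxy)phenoxy ring, after which the lower ring re-aromatises to the free phenol. The closest known reaction type is the acid-catalysed intramolecular 1,6-Friedel-Crafts addition of arenes to para-quinone methides generated from para-hydroxybenzyl alcohols; closure of ring C of a 4-arylflavan from C4 to C4a has not been described. Ring C closes in the 6-exo-trig mode with respect to the exocyclic C=C of 20, with C4–C4a as its only new bond. The new stereocentre C4 is controlled by allylic 1,3-strain: the ortho benzyloxy groups of the planar methide hold C3–H in its plane, the tethered ring can only arrive on the face that carries C2 and so bonds anti to the C3–O bond, giving the 3,4-trans (4β) product, which relaxes to the half-chair with the 2-aryl group equatorial and the 4-aryl group quasi-axial; the carbinol configuration of 18 is lost on ionisation, so both epimers converge. The step needs attack by the phloroglucinol-type ring and not by the catechol ring (indane formation), which the far higher nucleophilicity of the trioxygenated ring and the six-membered closure should secure; no regiocontrol is needed because the two ortho carbons are equivalent, and the cation forms under conditions much milder than those that cleave the benzylic aryl ether.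

Step 14
Reactants: 21 (2R,3R)-3,5,7-tris(benzyloxy)-2-[3,4-bis(benzyloxy)phenyl]-4β-[2,6-bis(benzyloxy)-4-hydroxyphenyl]chroman; 7 (2S,3S)-2-(benzyloxy)-3-[3,4-bis(benzyloxy)phenyl]-3-hydroxy-N-methoxy-N-methylpropanamide
Product: 22 (2S,3R)-2-(benzyloxy)-3-[3,4-bis(benzyloxy)phenyl]-N-methoxy-N-methyl-3-(aryloxy)propanamide whose aryloxy group is the phenoxide of 21
Conditions: PPh3, DIAD, toluene, −20 to 0 °C
Reagents that add atoms: none
Why: Mitsunobu etherification with inversion at the benzylic carbinol, the para phenol of 21 being its only acidic and unhindered site, which sets C2 of the middle unit as R.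

Step 15
Reactants: 22 middle-unit Weinreb amide
Product: 23 (2S,3R)-2-(benzyloxy)-3-[3,4-bis(benzyloxy)phenyl]-3-(aryloxy)propanal whose aryloxy group is the phenoxide of 21
Conditions: i-Bu2AlH, THF, −78 °C; aq. potassium sodium tartrate
Reagents that add atoms: none
Why: Weinreb amide reduction to the aldehyde through the stable chelated aluminate, as in step 10.

Step 16
Reactants: 17 [2,6-bis(benzyloxy)-4-(triisopropylsilyloxy)phenyl]magnesium bromide; 23 middle-unit aldehyde
Product: 24 1-[2,6-bis(benzyloxy)-4-(triisopropylsilyloxy)phenyl]propan-1-ol formed from 23 (both C1 epimers; other centres unchanged)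
Conditions: 17 (THF solution), THF, −78 to −20 °C; H2O
Reagents that add atoms: none
Why: Grignard 1,2-addition of the arylmagnesium reagent to the aldehyde, as in step 12, the carbinol configuration again being irrelevant.

Step 17
Reactants: 24 middle-unit diaryl carbinol
Product: 27 benzylated epicatechin-(4β→6)-epicatechin (each unit 3,5,7,3′,4′-penta-O-benzyl) bearing at C4 of the lower unit (4β; 3,4-trans) a 2,6-bis(benzyloxy)-4-hydroxyphenyl group, via phenol carbinol 25 (not isolated), via para-quinone methide 26 (not isolated)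
Conditions: n-Bu4NF, THF, 0 °C; then CF3CO2H, CH2Cl2, −40 to 0 °C
Reagents that add atoms: none
Why: Proposed new method: as in step 13, fluoride unmasks the para phenol, acid ionises the 2,6-dioxygenated 4-hydroxybenzyl alcohol to the para-quinone methide, and the phloroglucinol-type ring of the middle unit closes ring C by 6-exo-trig Friedel-Crafts attack of one of its two equivalent free carbons on the methide carbon, anti to the C3–O bond under allylic 1,3-strain control (3,4-trans), which fixes the 4→6 linkage because the ring oxygen lies para to the first interflavan carbon; the closest known reaction type is the acid-catalysed intramolecular 1,6-Friedel-Crafts addition of arenes to para-quinone methides generated from para-hydroxybenzyl alcohols.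

Step 18
Reactants: 27 benzylated dimer with free para phenol; 7 (2S,3S)-2-(benzyloxy)-3-[3,4-bis(benzyloxy)phenyl]-3-hydroxy-N-methoxy-N-methylpropanamide
Product: 28 (2S,3R)-2-(benzyloxy)-3-[3,4-bis(benzyloxy)phenyl]-N-methoxy-N-methyl-3-(aryloxy)propanamide whose aryloxy group is the phenoxide of 27
Conditions: PPh3, DIAD, toluene, −20 to 0 °C
Reagents that add atoms: none
Why: Mitsunobu etherification with inversion, which sets C2 of the bottom unit as R.

Step 19
Reactants: 28 bottom-unit Weinreb amide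
Product: 29 (2S,3R)-2-(benzyloxy)-3-[3,4-bis(benzyloxy)phenyl]-3-(aryloxy)propanal whose aryloxy group is the phenoxide of 27
Conditions: i-Bu2AlH, THF, −78 °C; aq. potassium sodium tartrate
Reagents that add atoms: none
Why: Weinreb amide reduction to the aldehyde, as in step 10.

Step 20
Reactants: 29 bottom-unit aldehyde
Product: 31 pentadeca-O-benzyl epicatechin-(4β→6)-epicatechin-(4β→6)-epicatechin, via flavan-4-ol 30 (not isolated)
Conditions: Et3SiH, CF3CO2H, CH2Cl2, −20 to 0 °C
Reagents that add atoms: none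
Why: intramolecular Friedel-Crafts hydroxyalkylation of the trioxygenated ring by the protonated aldehyde closes the bottom ring C, and the flavan-4-ol is reduced in the same pot by ionic hydrogenation (silane hydride transfer to the 5,7-dioxygenated benzylic cation), so C4 becomes a methylene and no new stereocentre arises.

Step 21
Reactants: 31 pentadeca-O-benzyl trimer
Product: 32 epicatechin-(4β→6)-epicatechin-(4β→6)-epicatechin (target)
Conditions: H2 (1 atm), Pd(OH)2/C, THF/MeOH/H2O, rt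
Reagents that add atoms: none
Why: hydrogenolysis of all fifteen benzyl ethers over Pd(OH)2 on carbon under neutral conditions, which should leave the benzylic C2–O1 bonds, the interflavan bonds and every stereocentre untouched.

Compound list
1 | (R)-4-benzyl-1,3-oxazolidine-2-thione | S=C1OC[C@@H](Cc2ccccc2)N1 | starting material
2 | (benzyloxy)acetyl chloride | O=C(Cl)COCc1ccccc1 | starting material
3 | (R)-4-benzyl-3-[(benzyloxy)acetyl]-1,3-oxazolidine-2-thione | S=C1OC[C@@H](Cc2ccccc2)N1C(=O)COCc1ccccc1 | intermediate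
4 | 3,4-bis(benzyloxy)benzaldehyde | O=Cc1ccc(OCc2ccccc2)c(OCc2ccccc2)c1 | starting material
5 | trichlorotitanium (Z)-enolate of 3 | S=C1OC[C@@H](Cc2ccccc2)N1/C(O[Ti](Cl)(Cl)Cl)=C/OCc1ccccc1 | intermediate (not isolated)
6 | (R)-4-benzyl-3-[(2S,3S)-2-(benzyloxy)-3-[3,4-bis(benzyloxy)phenyl]-3-hydroxypropanoyl]-1,3-oxazolidine-2-thione | S=C1OC[C@@H](Cc2ccccc2)N1C(=O)[C@@H](OCc1ccccc1)[C@H](c1ccc(OCc2ccccc2)c(OCc2ccccc2)c1)O | intermediate
7 | (2S,3S)-2-(benzyloxy)-3-[3,4-bis(benzyloxy)phenyl]-3-hydroxy-N-methoxy-N-methylpropanamide | CON(C)C(=O)[C@@H](OCc1ccccc1)[C@H](c1ccc(OCc2ccccc2)c(OCc2ccccc2)c1)O | intermediate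
8 | 2-bromoresorcinol | Oc1cccc(O)c1Br | starting material
9 | 2-bromo-1,3-bis(tert-butyldimethylsilyloxy)benzene | CC(C)(C)[Si](C)(C)Oc1cccc(O[Si](C)(C)C(C)(C)C)c1Br | intermediate
10 | 2-[4-bromo-3,5-bis(tert-butyldimethylsilyloxy)phenyl]-4,4,5,5-tetramethyl-1,3,2-dioxaborolane | CC(C)(C)[Si](C)(C)Oc1cc(B2OC(C)(C)C(C)(C)O2)cc(O[Si](C)(C)C(C)(C)C)c1Br | intermediate
11 | 2-[3,5-bis(benzyloxy)-4-bromophenyl]-4,4,5,5-tetramethyl-1,3,2-dioxaborolane | CC1(C)OB(c2cc(OCc3ccccc3)c(Br)c(OCc3ccccc3)c2)OC1(C)C | intermediate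
12 | 3,5-bis(benzyloxy)-4-bromophenol | Oc1cc(OCc2ccccc2)c(Br)c(OCc2ccccc2)c1 | intermediate
13 | [3,5-bis(benzyloxy)-4-bromophenoxy]triisopropylsilane | CC(C)[Si](Oc1cc(OCc2ccccc2)c(Br)c(OCc2ccccc2)c1)(C(C)C)C(C)C | intermediate
14 | 3,5-bis(benzyloxy)phenol | Oc1cc(OCc2ccccc2)cc(OCc2ccccc2)c1 | starting material
15 | (2S,3R)-2-(benzyloxy)-3-[3,4-bis(benzyloxy)phenyl]-3-[3,5-bis(benzyloxy)phenoxy]-N-methoxy-N-methylpropanamide | CON(C)C(=O)[C@@H](OCc1ccccc1)[C@@H](c1ccc(OCc2ccccc2)c(OCc2ccccc2)c1)Oc1cc(OCc2ccccc2)cc(OCc2ccccc2)c1 | intermediate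
16 | (2S,3R)-2-(benzyloxy)-3-[3,4-bis(benzyloxy)phenyl]-3-[3,5-bis(benzyloxy)phenoxy]propanal | O=C[C@@H](OCc1ccccc1)[C@@H](c1ccc(OCc2ccccc2)c(OCc2ccccc2)c1)Oc1cc(OCc2ccccc2)cc(OCc2ccccc2)c1 | intermediate
17 | [2,6-bis(benzyloxy)-4-(triisopropylsilyloxy)phenyl]magnesium bromide (THF solution) | Br[Mg]c1c(OCc2ccccc2)cc(O[Si](C(C)C)(C(C)C)C(C)C)cc1OCc1ccccc1 | intermediate
18 | 1-[2,6-bis(benzyloxy)-4-(triisopropylsilyloxy)phenyl]-2-(benzyloxy)-3-[3,4-bis(benzyloxy)phenyl]-3-[3,5-bis(benzyloxy)phenoxy]propan-1-ol, both C1 epimers, C2 and C3 as in 16 | CC(C)[Si](Oc1cc(OCc2ccccc2)c(C(O)[C@@H](OCc2ccccc2)[C@@H](c2ccc(OCc3ccccc3)c(OCc3ccccc3)c2)Oc2cc(OCc3ccccc3)cc(OCc3ccccc3)c2)c(OCc2ccccc2)c1)(C(C)C)C(C)C | intermediate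
19 | 4-hydroxyphenyl analogue of 18 (silyl group removed), both C1 epimers | Oc1cc(OCc2ccccc2)c(C(O)[C@@H](OCc2ccccc2)[C@@H](c2ccc(OCc3ccccc3)c(OCc3ccccc3)c2)Oc2cc(OCc3ccccc3)cc(OCc3ccccc3)c2)c(OCc2ccccc2)c1 | intermediate (not isolated)
20 | 3,5-bis(benzyloxy)-4-alkylidenecyclohexa-2,5-dien-1-one (para-quinone methide) whose alkylidene group is the C1–C3 chain of 19 with C2 and C3 unchanged | O=C1C=C(OCc2ccccc2)C(=C[C@@H](OCc2ccccc2)[C@@H](c2ccc(OCc3ccccc3)c(OCc3ccccc3)c2)Oc2cc(OCc3ccccc3)cc(OCc3ccccc3)c2)C(OCc2ccccc2)=C1 | intermediate (not isolated)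
21 | (2R,3R)-3,5,7-tris(benzyloxy)-2-[3,4-bis(benzyloxy)phenyl]-4β-[2,6-bis(benzyloxy)-4-hydroxyphenyl]chroman (3,4-trans) | c1ccccc1COc1cc(OCc2ccccc2)c2c(c1)O[C@H](c1ccc(OCc3ccccc3)c(OCc3ccccc3)c1)[C@H](OCc1ccccc1)[C@H]2c1c(OCc2ccccc2)cc(O)cc1OCc1ccccc1 | intermediate
22 | (2S,3R)-2-(benzyloxy)-3-[3,4-bis(benzyloxy)phenyl]-N-methoxy-N-methyl-3-(aryloxy)propanamide, aryloxy = phenoxide of 21 | CON(C)C(=O)[C@@H](OCc1ccccc1)[C@@H](c1ccc(OCc2ccccc2)c(OCc2ccccc2)c1)Oc1cc(OCc2ccccc2)c([C@@H]2[C@@H](OCc3ccccc3)[C@@H](c3ccc(OCc4ccccc4)c(OCc4ccccc4)c3)Oc3cc(OCc4ccccc4)cc(OCc4ccccc4)c32)c(OCc2ccccc2)c1 | intermediate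
23 | (2S,3R)-2-(benzyloxy)-3-[3,4-bis(benzyloxy)phenyl]-3-(aryloxy)propanal, aryloxy = phenoxide of 21 | O=C[C@@H](OCc1ccccc1)[C@@H](c1ccc(OCc2ccccc2)c(OCc2ccccc2)c1)Oc1cc(OCc2ccccc2)c([C@@H]2[C@@H](OCc3ccccc3)[C@@H](c3ccc(OCc4ccccc4)c(OCc4ccccc4)c3)Oc3cc(OCc4ccccc4)cc(OCc4ccccc4)c32)c(OCc2ccccc2)c1 | intermediate
24 | 1-[2,6-bis(benzyloxy)-4-(triisopropylsilyloxy)phenyl]propan-1-ol from 23, both C1 epimers | CC(C)[Si](Oc1cc(OCc2ccccc2)c(C(O)[C@@H](OCc2ccccc2)[C@@H](c2ccc(OCc3ccccc3)c(OCc3ccccc3)c2)Oc2cc(OCc3ccccc3)c([C@@H]3[C@@H](OCc4ccccc4)[C@@H](c4ccc(OCc5ccccc5)c(OCc5ccccc5)c4)Oc4cc(OCc5ccccc5)cc(OCc5ccccc5)c43)c(OCc3ccccc3)c2)c(OCc2ccccc2)c1)(C(C)C)C(C)C | intermediate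
25 | 4-hydroxyphenyl analogue of 24 (silyl group removed), both C1 epimers | Oc1cc(OCc2ccccc2)c(C(O)[C@@H](OCc2ccccc2)[C@@H](c2ccc(OCc3ccccc3)c(OCc3ccccc3)c2)Oc2cc(OCc3ccccc3)c([C@@H]3[C@@H](OCc4ccccc4)[C@@H](c4ccc(OCc5ccccc5)c(OCc5ccccc5)c4)Oc4cc(OCc5ccccc5)cc(OCc5ccccc5)c43)c(OCc3ccccc3)c2)c(OCc2ccccc2)c1 | intermediate (not isolated)
26 | para-quinone methide formed from 25 by loss of water | O=C1C=C(OCc2ccccc2)C(=C[C@@H](OCc2ccccc2)[C@@H](c2ccc(OCc3ccccc3)c(OCc3ccccc3)c2)Oc2cc(OCc3ccccc3)c([C@@H]3[C@@H](OCc4ccccc4)[C@@H](c4ccc(OCc5ccccc5)c(OCc5ccccc5)c4)Oc4cc(OCc5ccccc5)cc(OCc5ccccc5)c43)c(OCc3ccccc3)c2)C(OCc2ccccc2)=C1 | intermediate (not isolated)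
27 | deca-O-benzyl epicatechin-(4β→6)-epicatechin bearing at C4 of the lower unit (4β, 3,4-trans) a 2,6-bis(benzyloxy)-4-hydroxyphenyl group | c1ccccc1COc1cc(OCc2ccccc2)c2c(c1)O[C@H](c1ccc(OCc3ccccc3)c(OCc3ccccc3)c1)[C@H](OCc1ccccc1)[C@H]2c1c(OCc2ccccc2)cc2c(c1OCc1ccccc1)[C@H](c1c(OCc3ccccc3)cc(O)cc1OCc1ccccc1)[C@@H](OCc1ccccc1)[C@@H](c1ccc(OCc3ccccc3)c(OCc3ccccc3)c1)O2 | intermediate
28 | (2S,3R)-2-(benzyloxy)-3-[3,4-bis(benzyloxy)phenyl]-N-methoxy-N-methyl-3-(aryloxy)propanamide, aryloxy = phenoxide of 27 | CON(C)C(=O)[C@@H](OCc1ccccc1)[C@@H](c1ccc(OCc2ccccc2)c(OCc2ccccc2)c1)Oc1cc(OCc2ccccc2)c([C@@H]2[C@@H](OCc3ccccc3)[C@@H](c3ccc(OCc4ccccc4)c(OCc4ccccc4)c3)Oc3cc(OCc4ccccc4)c([C@@H]4[C@@H](OCc5ccccc5)[C@@H](c5ccc(OCc6ccccc6)c(OCc6ccccc6)c5)Oc5cc(OCc6ccccc6)cc(OCc6ccccc6)c54)c(OCc4ccccc4)c32)c(OCc2ccccc2)c1 | intermediate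
29 | (2S,3R)-2-(benzyloxy)-3-[3,4-bis(benzyloxy)phenyl]-3-(aryloxy)propanal, aryloxy = phenoxide of 27 | O=C[C@@H](OCc1ccccc1)[C@@H](c1ccc(OCc2ccccc2)c(OCc2ccccc2)c1)Oc1cc(OCc2ccccc2)c([C@@H]2[C@@H](OCc3ccccc3)[C@@H](c3ccc(OCc4ccccc4)c(OCc4ccccc4)c3)Oc3cc(OCc4ccccc4)c([C@@H]4[C@@H](OCc5ccccc5)[C@@H](c5ccc(OCc6ccccc6)c(OCc6ccccc6)c5)Oc5cc(OCc6ccccc6)cc(OCc6ccccc6)c54)c(OCc4ccccc4)c32)c(OCc2ccccc2)c1 | intermediate
30 | pentadeca-O-benzyl trimer carrying a hydroxyl at C4 of the bottom unit (flavan-4-ol, both C4 epimers) | c1ccccc1COc1cc(OCc2ccccc2)c2c(c1)O[C@H](c1ccc(OCc3ccccc3)c(OCc3ccccc3)c1)[C@H](OCc1ccccc1)[C@H]2c1c(OCc2ccccc2)cc2c(c1OCc1ccccc1)[C@H](c1c(OCc3ccccc3)cc3c(c1OCc1ccccc1)C(O)[C@@H](OCc1ccccc1)[C@@H](c1ccc(OCc4ccccc4)c(OCc4ccccc4)c1)O3)[C@@H](OCc1ccccc1)[C@@H](c1ccc(OCc3ccccc3)c(OCc3ccccc3)c1)O2 | intermediate (not isolated)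
31 | pentadeca-O-benzyl epicatechin-(4β→6)-epicatechin-(4β→6)-epicatechin | c1ccccc1COc1cc(OCc2ccccc2)c2c(c1)O[C@H](c1ccc(OCc3ccccc3)c(OCc3ccccc3)c1)[C@H](OCc1ccccc1)[C@H]2c1c(OCc2ccccc2)cc2c(c1OCc1ccccc1)[C@H](c1c(OCc3ccccc3)cc3c(c1OCc1ccccc1)C[C@@H](OCc1ccccc1)[C@@H](c1ccc(OCc4ccccc4)c(OCc4ccccc4)c1)O3)[C@@H](OCc1ccccc1)[C@@H](c1ccc(OCc3ccccc3)c(OCc3ccccc3)c1)O2 | intermediate
32 | epicatechin-(4β→6)-epicatechin-(4β→6)-epicatechin | Oc1cc(O)c2c(c1)O[C@H](c1ccc(O)c(O)c1)[C@H](O)[C@H]2c1c(O)cc2c(c1O)[C@H](c1c(O)cc3c(c1O)C[C@@H](O)[C@@H](c1ccc(O)c(O)c1)O3)[C@@H](O)[C@@H](c1ccc(O)c(O)c1)O2 | target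

Total step count: 21 steps.
Longest linear sequence: 16 steps (steps 4–8 and 11–21 from 2-bromoresorcinol 8).

Steps most likely to fail

Step 13 (Proposed new method). After ionisation the cation may lose the C3 proton, so that the quinone methide tautomerises to an enol ether styrene and C3 is erased. The catechol ring may also attack (five-membered closure), or the facial selectivity at C4 may be poor. The fallback uses known chemistry, sets out from aldehyde 16 and returns at 21. Aldehyde 16 would be cyclised without silane (BF3·OEt2, CH2Cl2, −40 °C; the Friedel-Crafts hydroxyalkylation of step 20) to the 2,3-cis 3,5,7-tris(benzyloxy)-2-[3,4-bis(benzyloxy)phenyl]chroman-4-ol F1. Phenol 14 would be silylated (TIPSCl, imidazole) to [3,5-bis(benzyloxy)phenoxy]triisopropylsilane F2. F1 and F2 would then be joined with catalytic TMSOTf (CH2Cl2, −78 °C), the established acid-promoted C4 arylation of 4-oxygenated flavan-3-ol derivatives, which gives 3,4-trans products; the bulky silyl ether should steer attack to the carbon para to it. This gives the triisopropylsilyl ether of 21 F3, and n-Bu4NF would release 21.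

Step 17 (Proposed new method). The same losses as in step 13 may occur. In addition, acid may cleave or scramble the first interflavan bond, and closure onto the more crowded ring may be slow. The fallback uses known chemistry, sets out from aldehyde 23 and returns at 27. Aldehyde 23 would be cyclised without silane (BF3·OEt2, CH2Cl2, −40 °C) to the deca-O-benzyl dimer carrying a hydroxyl at C4 of the lower unit F4. F4 would be arylated at that C4 with the silyl ether F2 under catalytic TMSOTf at −78 °C (3,4-trans, para to the silyloxy group) to give the triisopropylsilyl ether of 27 F5, and n-Bu4NF would release 27.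

Step 9. Under Mitsunobu activation, water may be eliminated across the acidic alpha C–H and the benzylic carbinol to give the alpha-benzyloxycinnamamide. Partial ionisation at the electron-rich benzylic carbon may also erode the inversion. The fallback moves the etherification to a substrate without a carbonyl group; it sets out from aldol adduct 6 and returns at aldehyde 16. Adduct 6 would be reduced with LiBH4 (THF/MeOH, 0 °C) to (2R,3S)-2-(benzyloxy)-3-[3,4-bis(benzyloxy)phenyl]propane-1,3-diol F6. The primary hydroxyl would be silylated selectively (TBSCl, imidazole) to the primary tert-butyldimethylsilyl ether F7. Mitsunobu etherification of F7 with phenol 14 (PPh3, DIAD), now free of an acidic alpha hydrogen, should give the inverted 3,5-bis(benzyloxy)phenyl ether F8. n-Bu4NF would give the primary alcohol F9, and Dess-Martin periodinane would oxidise it to 16.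

Further compounds
F1 | step 13 | 2,3-cis 3,5,7-tris(benzyloxy)-2-[3,4-bis(benzyloxy)phenyl]chroman-4-ol (2R, C4 epimers) | OC1[C@@H](OCc2ccccc2)[C@@H](c2ccc(OCc3ccccc3)c(OCc3ccccc3)c2)Oc2cc(OCc3ccccc3)cc(OCc3ccccc3)c21
F2 | step 13 | [3,5-bis(benzyloxy)phenoxy]triisopropylsilane | CC(C)[Si](Oc1cc(OCc2ccccc2)cc(OCc2ccccc2)c1)(C(C)C)C(C)C
F3 | step 13 | triisopropylsilyl ether of 21 | CC(C)[Si](Oc1cc(OCc2ccccc2)c([C@@H]2[C@@H](OCc3ccccc3)[C@@H](c3ccc(OCc4ccccc4)c(OCc4ccccc4)c3)Oc3cc(OCc4ccccc4)cc(OCc4ccccc4)c32)c(OCc2ccccc2)c1)(C(C)C)C(C)C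
F4 | step 17 | deca-O-benzyl epicatechin-(4β→6)-epicatechin carrying a hydroxyl at C4 of the lower unit (C4 epimers) | c1ccccc1COc1cc(OCc2ccccc2)c2c(c1)O[C@H](c1ccc(OCc3ccccc3)c(OCc3ccccc3)c1)[C@H](OCc1ccccc1)[C@H]2c1c(OCc2ccccc2)cc2c(c1OCc1ccccc1)C(O)[C@@H](OCc1ccccc1)[C@@H](c1ccc(OCc3ccccc3)c(OCc3ccccc3)c1)O2
F5 | step 17 | triisopropylsilyl ether of 27 | c1ccccc1COc1cc(OCc2ccccc2)c2c(c1)O[C@H](c1ccc(OCc3ccccc3)c(OCc3ccccc3)c1)[C@H](OCc1ccccc1)[C@H]2c1c(OCc2ccccc2)cc2c(c1OCc1ccccc1)[C@H](c1c(OCc3ccccc3)cc(O[Si](C(C)C)(C(C)C)C(C)C)cc1OCc1ccccc1)[C@@H](OCc1ccccc1)[C@@H](c1ccc(OCc3ccccc3)c(OCc3ccccc3)c1)O2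
F6 | step 9 | (2R,3S)-2-(benzyloxy)-3-[3,4-bis(benzyloxy)phenyl]propane-1,3-diol | OC[C@@H](OCc1ccccc1)[C@H](c1ccc(OCc2ccccc2)c(OCc2ccccc2)c1)O
F7 | step 9 | primary tert-butyldimethylsilyl ether of F6 | CC(C)(C)[Si](C)(C)OC[C@@H](OCc1ccccc1)[C@H](c1ccc(OCc2ccccc2)c(OCc2ccccc2)c1)O
F8 | step 9 | 3,5-bis(benzyloxy)phenyl ether of F7, benzylic centre inverted | CC(C)(C)[Si](C)(C)OC[C@@H](OCc1ccccc1)[C@@H](c1ccc(OCc2ccccc2)c(OCc2ccccc2)c1)Oc1cc(OCc2ccccc2)cc(OCc2ccccc2)c1
F9 | step 9 | primary alcohol from F8 (alcohol corresponding to aldehyde 16) | OC[C@@H](OCc1ccccc1)[C@@H](c1ccc(OCc2ccccc2)c(OCc2ccccc2)c1)Oc1cc(OCc2ccccc2)cc(OCc2ccccc2)c1
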